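**Retrosynthetic overview**

- The target is cut at the upper-unit C2–C3 bond and at the interflavan C4(upper)–C6(lower) bond. This leads back to an open-chain (E)-enol acetate carrying a mixed O-aryl O-methyl acetal (upper ring A, C3, C4 and the ring B aldehyde carbon C2) and to the (2R,3R)-dihydroflavonol of the lower unit.
- Enabling feature: upper C4 is benzylic to ring A, para to the C7 oxygen and ortho to O1. When the acetoxy-bearing alkene carbon C3 attacks the O1=C2 oxocarbenium ion, the product is the quinone-methide-stabilised flavan-4-yl cation, the electrophile of proanthocyanidin biosynthesis; lower C6 (ortho to O7, para to O1) is its matching nucleophile.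
- Ring order: lower ring C first (chalcone epoxide to dihydroflavonol), then upper ring C in the key one-pot cascade, which also forms the interflavan bond and sets upper C2, C3 and C4.
- Endgame: hydrogenolysis (six benzyl ethers and a blocking bromine), then hydride reduction of the lower C4 ketone to the 3,4-trans diol with loss of the acetate.

Key step: step 13

Remark on the structure: the upper unit is read as 2,3-trans-3,4-trans (2S,3R,4S) and the lower unit as 2,3-trans-3,4-trans (2R,3S,4R), joined C4(upper)–C6(lower).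

The enantiomer of the phosphoramide acid of step 13 is chosen to deliver the 2S series. The sense of induction has to be confirmed on a model.

**Fragment 1 (lower unit)**

Step 1
Reactants: 1 2,3,4-trihydroxyacetophenone
Product: 2 1-[3,4-bis(benzyloxy)-2-hydroxyphenyl]ethanone
Conditions: BnBr (2.1 equiv), K2CO3, DMF, rt
Reagents that add atoms: benzyl bromide, BrCc1ccccc1
Why: Williamson etherification in which the 2-hydroxyl, hydrogen-bonded to the acetyl carbonyl, is the least nucleophilic, so two equivalents of BnBr should take only the 4- and 3-hydroxyls.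

Step 2
Reactants: 2 1-[3,4-bis(benzyloxy)-2-hydroxyphenyl]ethanone
Product: 3 1-[3,4-bis(benzyloxy)-2-(methoxymethoxy)phenyl]ethanone
Conditions: NaH, MOMCl, DMF, 0 °C
Reagents that add atoms: chloromethyl methyl ether, COCCl
Why: Williamson-type O-alkylation of the sodium phenoxide gives a MOM ether that survives the basic steps and is removed by acid in step 5.

Step 3
Reactants: 3 1-[3,4-bis(benzyloxy)-2-(methoxymethoxy)phenyl]ethanone, 4 4-(benzyloxy)benzaldehyde
Product: 5 (E)-1-[3,4-bis(benzyloxy)-2-(methoxymethoxy)phenyl]-3-[4-(benzyloxy)phenyl]prop-2-en-1-one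
Conditions: KOH (aq.), EtOH–THF, rt
Reagents that add atoms: none
Why: Claisen–Schmidt aldol condensation, in which dehydration of the aldol should give the conjugated E-enone.

Step 4
Reactants: 5 (E)-1-[3,4-bis(benzyloxy)-2-(methoxymethoxy)phenyl]-3-[4-(benzyloxy)phenyl]prop-2-en-1-one
Product: 6 [3,4-bis(benzyloxy)-2-(methoxymethoxy)phenyl]{(2R,3S)-3-[4-(benzyloxy)phenyl]oxiran-2-yl}methanone
Conditions: poly-L-leucine, urea–H2O2, DBU, THF, rt
Reagents that add atoms: hydrogen peroxide (as its urea adduct), OO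
Why: Juliá–Colonna epoxidation, in which the hydroperoxide adds to the enone inside the helical poly-L-leucine, should give the trans-(2R,3S)-epoxide with both new stereocentres set by the catalyst.

Step 5
Reactants: 6 [3,4-bis(benzyloxy)-2-(methoxymethoxy)phenyl]{(2R,3S)-3-[4-(benzyloxy)phenyl]oxiran-2-yl}methanone
Product: 7 (2R,3R)-7,8-bis(benzyloxy)-2-[4-(benzyloxy)phenyl]-3-hydroxy-2,3-dihydro-4H-chromen-4-one
Conditions: conc. HCl, MeOH–THF, 55 °C
Reagents that add atoms: none
Why: Acid removes the MOM group and the freed phenol opens the epoxide at the benzylic carbon with inversion (intramolecular epoxide opening, 6-endo), so the retained carbinol centre (C3) and the inverted benzylic centre (C2) should give the 2,3-trans (2R,3R)-dihydroflavonol.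

**Fragment 2 (upper unit precursor)**

Step 6
Reactants: 8 2,3,4-trihydroxybenzaldehyde
Product: 9 3,4-bis(benzyloxy)-2-hydroxybenzaldehyde
Conditions: BnBr (2.1 equiv), K2CO3, DMF, rt
Reagents that add atoms: benzyl bromide, BrCc1ccccc1
Why: Williamson etherification that should leave the 2-hydroxyl, hydrogen-bonded to the formyl group, untouched.

Step 7
Reactants: 9 3,4-bis(benzyloxy)-2-hydroxybenzaldehyde
Product: 10 3,4-bis(benzyloxy)-5-bromo-2-hydroxybenzaldehyde
Conditions: NBS, MeCN, 0 °C → rt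
Reagents that add atoms: N-bromosuccinimide, O=C1CCC(=O)N1Br
Why: Electrophilic aromatic bromination at the only position para to the free hydroxyl and ortho to a benzyloxy group installs a bromine that later blocks C6 of the upper ring A against self-condensation.

Step 8
Reactants: 4 4-(benzyloxy)benzaldehyde
Product: 11 1-(benzyloxy)-4-(dimethoxymethyl)benzene
Conditions: HC(OMe)3, p-TsOH (cat.), MeOH, rt; Et3N quench
Reagents that add atoms: trimethyl orthoformate, COC(OC)OC; methanol, CO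
Why: Acid-catalysed acetalisation, driven by the orthoformate as water scavenger.

Step 9
Reactants: 11 1-(benzyloxy)-4-(dimethoxymethyl)benzene
Product: 12 1-(benzyloxy)-4-[chloro(methoxy)methyl]benzene
Conditions: AcCl (1.1 equiv), SOCl2 (cat.), CH2Cl2, 0 °C → rt; evaporation, used crude
Reagents that add atoms: acetyl chloride, CC(=O)Cl
Why: Acetyl chloride exchanges one methoxy group of the acetal for chloride (α-chloro ether formation from an acetal) with loss of methyl acetate.

Step 10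
Reactants: 10 3,4-bis(benzyloxy)-5-bromo-2-hydroxybenzaldehyde, 12 1-(benzyloxy)-4-[chloro(methoxy)methyl]benzene
Product: 13 3,4-bis(benzyloxy)-2-{[4-(benzyloxy)phenyl](methoxy)methoxy}-5-bromobenzaldehyde
Conditions: iPr2NEt, CH2Cl2, 0 °C → rt; chromatography on Et3N-deactivated silica
Reagents that add atoms: none
Why: Williamson-type O-alkylation of the acidic salicylaldehyde phenol by the reactive α-chloro ether (as in MOM ether formation) should give the base-stable mixed O-aryl O-methyl acetal, the latent O-aryl oxocarbenium ion.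

Step 11
Reactants: 13 3,4-bis(benzyloxy)-2-{[4-(benzyloxy)phenyl](methoxy)methoxy}-5-bromobenzaldehyde
Product: 14 2-[(E)-2-(3,4-bis(benzyloxy)-2-{[4-(benzyloxy)phenyl](methoxy)methoxy}-5-bromophenyl)ethenyl]-4,4,5,5-tetramethyl-1,3,2-dioxaborolane
Conditions: CH2(Bpin)2, LiTMP (lithium 2,2,6,6-tetramethylpiperidide), THF, −78 °C → rt
Reagents that add atoms: bis[(pinacolato)boryl]methane, CC1(C)OB(CB2OC(C)(C)C(C)(C)O2)OC1(C)C
Why: Boron-Wittig olefination, in which the α-boryl carbanion adds to the aldehyde and syn-elimination of the borate should give the E-alkenyl boronate.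

Step 12
Reactants: 14 2-[(E)-2-(3,4-bis(benzyloxy)-2-{[4-(benzyloxy)phenyl](methoxy)methoxy}-5-bromophenyl)ethenyl]-4,4,5,5-tetramethyl-1,3,2-dioxaborolane
Product: 15 (E)-2-(3,4-bis(benzyloxy)-2-{[4-(benzyloxy)phenyl](methoxy)methoxy}-5-bromophenyl)ethenyl acetate
Conditions: Cu(OAc)2 (2 equiv), Et3N, 4 Å MS, MeCN, air, rt
Reagents that add atoms: Cu(OAc)2, CC(=O)[O-].CC(=O)[O-].[Cu+2]
Why: Chan–Lam–Evans-type oxidative C–O coupling of the alkenyl boronate with acetate on copper proceeds with retention of alkene geometry and should give the E-enol acetate, with Et3N keeping the medium non-acidic for the acetal.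

**Union and endgame**

Step 13
Reactants: 15 (E)-2-(3,4-bis(benzyloxy)-2-{[4-(benzyloxy)phenyl](methoxy)methoxy}-5-bromophenyl)ethenyl acetate, 7 (2R,3R)-7,8-bis(benzyloxy)-2-[4-(benzyloxy)phenyl]-3-hydroxy-2,3-dihydro-4H-chromen-4-one
Product: 19 (2S,3R,4S)-7,8-bis(benzyloxy)-4-{(2R,3R)-7,8-bis(benzyloxy)-2-[4-(benzyloxy)phenyl]-3-hydroxy-4-oxo-3,4-dihydro-2H-chromen-6-yl}-2-[4-(benzyloxy)phenyl]-6-bromo-3,4-dihydro-2H-chromen-3-yl acetate, via oxocarbenium ion 16 (not isolated), via flavan-4-yl cation 17 (not isolated), via 4-methoxyflavan adduct 18 (not isolated)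
Conditions: 3,3'-bis(2,4,6-triisopropylphenyl)-1,1'-binaphthyl-2,2'-diyl N-triflylphosphoramide (10 mol %, single enantiomer as required for the 2S series), toluene–CH2Cl2, −60 °C until 15 is consumed; then 7 (3 equiv), 5 Å MS, TMSOTf (0.2 equiv), −40 → −20 °C; Et3N quench
Reagents that add atoms: none
Why: Proposed new method: the chiral phosphoramide acid ionises the mixed acetal (net loss of MeOH) to the O-aryl oxocarbenium ion 16 as a contact ion pair, whose carbon C2 is attacked by the acetoxy-bearing alkene carbon C3 (the nucleophilic terminus of a para-benzyloxystyrene) in a Prins cyclisation that closes ring C and gives the flavan-4-yl cation 17, which is stored reversibly as its methanol adduct 18, then re-ionised by TMSOTf and captured at C6 of 7 in a Friedel–Crafts step. The closest known reaction types are Prins cyclisation–Friedel–Crafts cascades of oxocarbenium ions, enantioselective additions to benzopyran-derived oxocarbenium ions paired with chiral phosphoramide anions, and the Lewis-acid coupling of 4-alkoxyflavans with flavonoid A rings. Ring C, the only ring formed, closes in the 6-endo-trig mode (O1=C2 and C3=C4 both endocyclic) through a half-chair in which the C2 aryl and C3 acetoxy groups are pseudo-equatorial. C2 (S) is set by the chiral counter-anion, C3 (R, 2,3-trans) by the E geometry of the enol acetate, and C4 (S, 3,4-trans) by attack of the arene anti to the C3 acetoxy group, supported by acetoxonium participation. The step needs attack through C3 and not C4 of the alkene (secured by the benzylic, para-oxygen-stabilised C4 cation and by six- over five-membered ring closure), reaction at C6 of 7 (the only position ortho to O7 and para to O1, C5 lying next to the carbonyl-bearing carbon) and no oligomerisation (secured by the bromine at C6 of the upper ring A, by the staged addition and by the excess of 7).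

Step 14
Reactants: 19 (2S,3R,4S)-7,8-bis(benzyloxy)-4-{(2R,3R)-7,8-bis(benzyloxy)-2-[4-(benzyloxy)phenyl]-3-hydroxy-4-oxo-3,4-dihydro-2H-chromen-6-yl}-2-[4-(benzyloxy)phenyl]-6-bromo-3,4-dihydro-2H-chromen-3-yl acetate
Product: 20 (2S,3R,4S)-7,8-dihydroxy-2-(4-hydroxyphenyl)-4-[(2R,3R)-3,7,8-trihydroxy-2-(4-hydroxyphenyl)-4-oxo-3,4-dihydro-2H-chromen-6-yl]-3,4-dihydro-2H-chromen-3-yl acetate
Conditions: H2 (1 atm), Pd(OH)2/C, NaOAc (1.5 equiv), THF–MeOH, rt
Reagents that add atoms: none
Why: Catalytic hydrogenolysis should cleave the six benzyl ethers and the aryl C–Br bond, while the chromanone carbonyl, the acetate, the cyclic benzylic ethers and the interflavan bond survive under these neutral, buffered conditions.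

Step 15
Reactants: 20 (2S,3R,4S)-7,8-dihydroxy-2-(4-hydroxyphenyl)-4-[(2R,3R)-3,7,8-trihydroxy-2-(4-hydroxyphenyl)-4-oxo-3,4-dihydro-2H-chromen-6-yl]-3,4-dihydro-2H-chromen-3-yl acetate
Product: 21 (2R,3S,4R)-2-(4-hydroxyphenyl)-6-[(2S,3R,4S)-3,7,8-trihydroxy-2-(4-hydroxyphenyl)-3,4-dihydro-2H-chromen-4-yl]-3,4-dihydro-2H-chromene-3,4,7,8-tetrol
Conditions: LiBH4 (excess), THF–MeOH, 0 °C → rt, argon; AcOH to pH 6
Reagents that add atoms: none
Why: Borohydride reduction, with axial hydride delivery to the C4 carbonyl of the 2,3-trans-dihydroflavonol, should give the equatorial 4-hydroxyl (3,4-trans, 4R) under control of the ring conformation fixed by C2 and C3, and LiBH4 also cleaves the acetate reductively in the same operation.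

**Compound list**

1 | 2,3,4-trihydroxyacetophenone | CC(=O)c1ccc(O)c(O)c1O | starting material
2 | 1-[3,4-bis(benzyloxy)-2-hydroxyphenyl]ethanone | CC(=O)c1ccc(OCc2ccccc2)c(OCc2ccccc2)c1O | intermediate
3 | 1-[3,4-bis(benzyloxy)-2-(methoxymethoxy)phenyl]ethanone | CC(=O)c1ccc(OCc2ccccc2)c(OCc2ccccc2)c1OCOC | intermediate
4 | 4-(benzyloxy)benzaldehyde | O=Cc1ccc(OCc2ccccc2)cc1 | starting material
5 | (E)-1-[3,4-bis(benzyloxy)-2-(methoxymethoxy)phenyl]-3-[4-(benzyloxy)phenyl]prop-2-en-1-one | COCOc1c(C(=O)/C=C/c2ccc(OCc3ccccc3)cc2)ccc(OCc2ccccc2)c1OCc1ccccc1 | intermediate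
6 | [3,4-bis(benzyloxy)-2-(methoxymethoxy)phenyl]{(2R,3S)-3-[4-(benzyloxy)phenyl]oxiran-2-yl}methanone | COCOc1c(C(=O)[C@@H]2O[C@H]2c2ccc(OCc3ccccc3)cc2)ccc(OCc2ccccc2)c1OCc1ccccc1 | intermediate
7 | (2R,3R)-7,8-bis(benzyloxy)-2-[4-(benzyloxy)phenyl]-3-hydroxy-2,3-dihydro-4H-chromen-4-one | c1ccccc1COc1ccc([C@H]2Oc3c(ccc(OCc4ccccc4)c3OCc3ccccc3)C(=O)[C@@H]2O)cc1 | intermediate
8 | 2,3,4-trihydroxybenzaldehyde | O=Cc1ccc(O)c(O)c1O | starting material
9 | 3,4-bis(benzyloxy)-2-hydroxybenzaldehyde | O=Cc1ccc(OCc2ccccc2)c(OCc2ccccc2)c1O | intermediate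
10 | 3,4-bis(benzyloxy)-5-bromo-2-hydroxybenzaldehyde | O=Cc1cc(Br)c(OCc2ccccc2)c(OCc2ccccc2)c1O | intermediate
11 | 1-(benzyloxy)-4-(dimethoxymethyl)benzene | COC(OC)c1ccc(OCc2ccccc2)cc1 | intermediate
12 | 1-(benzyloxy)-4-[chloro(methoxy)methyl]benzene (racemic) | COC(Cl)c1ccc(OCc2ccccc2)cc1 | intermediate
13 | 3,4-bis(benzyloxy)-2-{[4-(benzyloxy)phenyl](methoxy)methoxy}-5-bromobenzaldehyde (racemic at the acetal carbon) | O=Cc1cc(Br)c(OCc2ccccc2)c(OCc2ccccc2)c1OC(OC)c1ccc(OCc2ccccc2)cc1 | intermediate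
14 | 2-[(E)-2-(3,4-bis(benzyloxy)-2-{[4-(benzyloxy)phenyl](methoxy)methoxy}-5-bromophenyl)ethenyl]-4,4,5,5-tetramethyl-1,3,2-dioxaborolane | CC1(C)OB(/C=C/c2cc(Br)c(OCc3ccccc3)c(OCc3ccccc3)c2OC(OC)c2ccc(OCc3ccccc3)cc2)OC1(C)C | intermediate
15 | (E)-2-(3,4-bis(benzyloxy)-2-{[4-(benzyloxy)phenyl](methoxy)methoxy}-5-bromophenyl)ethenyl acetate | CC(=O)O/C=C/c1cc(Br)c(OCc2ccccc2)c(OCc2ccccc2)c1OC(OC)c1ccc(OCc2ccccc2)cc1 | intermediate
16 | {2-[(E)-2-acetoxyethenyl]-5,6-bis(benzyloxy)-4-bromophenyl}[4-(benzyloxy)benzylidene]oxonium (O-aryl oxocarbenium ion) | CC(=O)O/C=C/c1cc(Br)c(OCc2ccccc2)c(OCc2ccccc2)c1[O+]=Cc1ccc(OCc2ccccc2)cc1 | intermediate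
17 | (2S,3R)-3-acetoxy-7,8-bis(benzyloxy)-2-[4-(benzyloxy)phenyl]-6-bromochroman-4-ylium (flavan-4-yl cation) | [CH+]1c2cc(Br)c(OCc3ccccc3)c(OCc3ccccc3)c2O[C@@H](c2ccc(OCc3ccccc3)cc2)[C@@H]1OC(C)=O | intermediate
18 | (2S,3R)-7,8-bis(benzyloxy)-2-[4-(benzyloxy)phenyl]-6-bromo-4-methoxy-3,4-dihydro-2H-chromen-3-yl acetate (both C4 epimers) | COC1c2cc(Br)c(OCc3ccccc3)c(OCc3ccccc3)c2O[C@@H](c2ccc(OCc3ccccc3)cc2)[C@@H]1OC(C)=O | intermediate
19 | (2S,3R,4S)-7,8-bis(benzyloxy)-4-{(2R,3R)-7,8-bis(benzyloxy)-2-[4-(benzyloxy)phenyl]-3-hydroxy-4-oxo-3,4-dihydro-2H-chromen-6-yl}-2-[4-(benzyloxy)phenyl]-6-bromo-3,4-dihydro-2H-chromen-3-yl acetate | C(c1ccccc1)Oc1ccc([C@H]2Oc3c(cc([C@H]4c5cc(Br)c(OCc6ccccc6)c(OCc6ccccc6)c5O[C@@H](c5ccc(OCc6ccccc6)cc5)[C@@H]4OC(C)=O)c(OCc6ccccc6)c3OCc3ccccc3)C(=O)[C@@H]2O)cc1 | intermediate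
20 | (2S,3R,4S)-7,8-dihydroxy-2-(4-hydroxyphenyl)-4-[(2R,3R)-3,7,8-trihydroxy-2-(4-hydroxyphenyl)-4-oxo-3,4-dihydro-2H-chromen-6-yl]-3,4-dihydro-2H-chromen-3-yl acetate | Oc1ccc([C@H]2Oc3c(cc([C@H]4c5ccc(O)c(O)c5O[C@@H](c5ccc(O)cc5)[C@@H]4OC(C)=O)c(O)c3O)C(=O)[C@@H]2O)cc1 | intermediate
21 | (2R,3S,4R)-2-(4-hydroxyphenyl)-6-[(2S,3R,4S)-3,7,8-trihydroxy-2-(4-hydroxyphenyl)-3,4-dihydro-2H-chromen-4-yl]-3,4-dihydro-2H-chromene-3,4,7,8-tetrol | Oc1ccc([C@H]2Oc3c(cc([C@H]4c5ccc(O)c(O)c5O[C@@H](c5ccc(O)cc5)[C@@H]4O)c(O)c3O)[C@@H](O)[C@@H]2O)cc1 | target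

**Summary**

Total step count: 15. Longest linear sequence: 8 steps (for example 8 → 21 through steps 6, 7, 10, 11, 12, 13, 14 and 15; the sequences from 1 and from 4 are equally long).

Steps most likely to fail:

1. Step 13 (Proposed new method). The processes that may defeat it are:
   - insufficient facial discrimination of the oxocarbenium ion by the chiral counter-anion, which would give the diastereomer with an upper unit of the opposite series;
   - ring closure through C4 of the enol acetate to a five-membered ring;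
   - closure through a boat-like rather than half-chair transition state, eroding the 2,3-trans selectivity;
   - proton loss from the flavan-4-yl cation or Friedel–Crafts attack on the methyl oxocarbenium fragment outrunning the intended arylation.

   Fallback by known chemistry, setting out from chalcone 5 and returning to the route at 21: Juliá–Colonna epoxidation with poly-D-leucine should give the (2S,3R)-epoxy ketone F1. HCl in MeOH should then cyclise it to the (2S,3S)-dihydroflavonol F2, and NaBH4 should reduce this to the all-trans (2S,3R,4S)-flavan-3,4-diol F3. Slow addition of F3 to a five-fold excess of 7 with BF3·OEt2 in CH2Cl2 at 0 °C, the classical condensation of a flavan-3,4-diol with a phenolic nucleophile through the flavan-4-yl cation, should give the benzylated 3,4-trans biflavonoid ketone F4. Hydrogenolysis over Pd(OH)2/C should give the hexaphenolic ketone F5, and NaBH4 in EtOH reduces F5 to 21.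

2. Step 12. Acid- or copper-promoted cleavage of the mixed acetal, protodeboronation, or loss of the E geometry during the C–O coupling may occur. Fallback, setting out from 14 and returning at 15: oxidation of the alkenyl boronate with NaBO3·4H2O in THF–H2O should give the arylacetaldehyde F6. O-Acetylation of its enol (Ac2O, Et3N, DMAP, CH2Cl2) should then give the E-enol acetate 15 together with the Z-enol acetate F7, from which 15 is separated by chromatography.

3. Step 15. Incomplete reductive cleavage of the acetate in the presence of six phenoxides, base-induced air oxidation of the 7,8-dihydroxy rings, or poor facial selectivity at C4 may occur. Fallback, setting out from 19 and returning at 21, with reduction and deacylation done before deprotection: NaBH4 in THF–MeOH should give the benzylated flavan-3,4-diol acetate F8. K2CO3 in MeOH should then remove the acetate to give the benzylated tetrol F9. Brief hydrogenolysis (H2, Pd(OH)2/C, NaOAc, EtOAc–MeOH), stopped as soon as the benzyl ethers and the bromine are gone so that the benzylic C4 hydroxyl is kept, gives 21.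

**Further compounds**

F1 | step 13 | [3,4-bis(benzyloxy)-2-(methoxymethoxy)phenyl]{(2S,3R)-3-[4-(benzyloxy)phenyl]oxiran-2-yl}methanone | COCOc1c(C(=O)[C@H]2O[C@@H]2c2ccc(OCc3ccccc3)cc2)ccc(OCc2ccccc2)c1OCc1ccccc1
F2 | step 13 | (2S,3S)-7,8-bis(benzyloxy)-2-[4-(benzyloxy)phenyl]-3-hydroxy-2,3-dihydro-4H-chromen-4-one | c1ccccc1COc1ccc([C@@H]2Oc3c(ccc(OCc4ccccc4)c3OCc3ccccc3)C(=O)[C@H]2O)cc1
F3 | step 13 | (2S,3R,4S)-7,8-bis(benzyloxy)-2-[4-(benzyloxy)phenyl]-3,4-dihydro-2H-chromene-3,4-diol | c1ccccc1COc1ccc([C@@H]2Oc3c(ccc(OCc4ccccc4)c3OCc3ccccc3)[C@H](O)[C@H]2O)cc1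
F4 | step 13 | (2R,3R)-7,8-bis(benzyloxy)-6-{(2S,3R,4R)-7,8-bis(benzyloxy)-2-[4-(benzyloxy)phenyl]-3-hydroxy-3,4-dihydro-2H-chromen-4-yl}-2-[4-(benzyloxy)phenyl]-3-hydroxy-2,3-dihydro-4H-chromen-4-one (upper unit all-trans as in 19; the C4 descriptor changes only through the ranking rules) | C(c1ccccc1)Oc1ccc([C@H]2Oc3c(cc([C@H]4c5ccc(OCc6ccccc6)c(OCc6ccccc6)c5O[C@@H](c5ccc(OCc6ccccc6)cc5)[C@@H]4O)c(OCc6ccccc6)c3OCc3ccccc3)C(=O)[C@@H]2O)cc1
F5 | step 13 | (2R,3R)-3,7,8-trihydroxy-2-(4-hydroxyphenyl)-6-[(2S,3R,4S)-3,7,8-trihydroxy-2-(4-hydroxyphenyl)-3,4-dihydro-2H-chromen-4-yl]-2,3-dihydro-4H-chromen-4-one | Oc1ccc([C@H]2Oc3c(cc([C@H]4c5ccc(O)c(O)c5O[C@@H](c5ccc(O)cc5)[C@@H]4O)c(O)c3O)C(=O)[C@@H]2O)cc1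
F6 | step 12 | 2-(3,4-bis(benzyloxy)-2-{[4-(benzyloxy)phenyl](methoxy)methoxy}-5-bromophenyl)acetaldehyde | O=CCc1cc(Br)c(OCc2ccccc2)c(OCc2ccccc2)c1OC(OC)c1ccc(OCc2ccccc2)cc1
F7 | step 12 | (Z)-2-(3,4-bis(benzyloxy)-2-{[4-(benzyloxy)phenyl](methoxy)methoxy}-5-bromophenyl)ethenyl acetate | CC(=O)O/C=C\c1cc(Br)c(OCc2ccccc2)c(OCc2ccccc2)c1OC(OC)c1ccc(OCc2ccccc2)cc1
F8 | step 15 | (2S,3R,4S)-7,8-bis(benzyloxy)-4-{(2R,3S,4R)-7,8-bis(benzyloxy)-2-[4-(benzyloxy)phenyl]-3,4-dihydroxy-3,4-dihydro-2H-chromen-6-yl}-2-[4-(benzyloxy)phenyl]-6-bromo-3,4-dihydro-2H-chromen-3-yl acetate | C(c1ccccc1)Oc1ccc([C@H]2Oc3c(cc([C@H]4c5cc(Br)c(OCc6ccccc6)c(OCc6ccccc6)c5O[C@@H](c5ccc(OCc6ccccc6)cc5)[C@@H]4OC(C)=O)c(OCc6ccccc6)c3OCc3ccccc3)[C@@H](O)[C@@H]2O)cc1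
F9 | step 15 | (2R,3S,4R)-7,8-bis(benzyloxy)-6-{(2S,3R,4S)-7,8-bis(benzyloxy)-2-[4-(benzyloxy)phenyl]-6-bromo-3-hydroxy-3,4-dihydro-2H-chromen-4-yl}-2-[4-(benzyloxy)phenyl]-3,4-dihydro-2H-chromene-3,4-diol | C(c1ccccc1)Oc1ccc([C@H]2Oc3c(cc([C@H]4c5cc(Br)c(OCc6ccccc6)c(OCc6ccccc6)c5O[C@@H](c5ccc(OCc6ccccc6)cc5)[C@@H]4O)c(OCc6ccccc6)c3OCc3ccccc3)[C@@H](O)[C@@H]2O)cc1
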